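**Retrosynthetic overview**

1. The C12–C13 bond is cut last: the imide ring is bought as maleimide and joined to a C12 aldehyde by a Stetter reaction, then C12 and C13 are set by dynamic kinetic reduction. Ring A is bought as ketoisophorone, whose C2 oxygen becomes the chloride by inversion.
2. Enabling feature: ring B holds the homoallylic alcohol C6(OH)–C7H2–C8(=C17H2), a carbonyl-ene retron. Opening C6–C7 leaves the aldehyde O=C6–C5–C10–C9–C8(CH3)=C7H2, which is the oxy-Cope product of the 1,5-dien-3-ol C10=C5–C6(OH)–C7H2–C8(CH3)=C9H.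
3. Key step: in one flask the C6 alkoxide shifts the C7–C8–C9 unit from C6 to C10 ([3,3]) and the freed C6 aldehyde takes C7 back (ene). This gives ring B, the quaternary C10, C5, C6, C9 and the exocyclic methylene from a monocyclic dienol with one carbinol stereocentre.
4. The dienol comes from the ring A enal, an allenylboronate (C7–C9), Me3Al (C17) and oxirane (C11–C12).
5. Ring order: ring A and the imide ring are present in purchased materials; ring B is the only ring closed in the route and the last.

Key step: step 10

Remark: labdane numbering is used (ring A C1–C5/C10, ring B C5–C10, C17 exocyclic methylene, C20 angular methyl, C11–C12 chain, C13–C16 imide carbons); the sense of induction of each chiral catalyst is assigned by analogy and is to be checked on first use.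

**Route**

Step 1
Reactants: 1 2,6,6-trimethylcyclohex-2-ene-1,4-dione (ketoisophorone)
Product: 2 (4R)-4-hydroxy-2,6,6-trimethylcyclohex-2-en-1-one
Conditions: RuCl(p-cymene)[(R,R)-TsDPEN] (cat.), HCO2H/Et3N 5:2, CH2Cl2, rt
Reagents that add atoms: none
Why: Noyori asymmetric transfer hydrogenation reduces only the C4 carbonyl, because the C1 carbonyl is shielded by the gem-dimethyl carbon and the methyl-bearing alkene carbon, and the chiral ruthenium hydride sets the carbinol as R by the facial rule known for aryl alkyl ketones, with the alkenyl group in the place of the aryl group.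

Step 2
Reactants: 2 (4R)-4-hydroxy-2,6,6-trimethylcyclohex-2-en-1-one
Product: 3 (4R)-4-[(tert-butyldimethylsilyl)oxy]-2,6,6-trimethylcyclohex-2-en-1-one
Conditions: TBSCl, imidazole, DMF, rt
Reagents that add atoms: tert-butyldimethylsilyl chloride, CC(C)(C)[Si](C)(C)Cl
Why: Standard silyl ether formation masks the secondary hydroxyl for the hydride and enolate chemistry of step 3 without touching the stereocentre.

Step 3
Reactants: 3 (4R)-4-[(tert-butyldimethylsilyl)oxy]-2,6,6-trimethylcyclohex-2-en-1-one
Product: 5 (4S)-4-[(tert-butyldimethylsilyl)oxy]-2,6,6-trimethylcyclohex-1-en-1-yl trifluoromethanesulfonate, via lithium enolate 4 (not isolated)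
Conditions: LiBH(s-Bu)3, THF, −78 °C; then PhNTf2, −78 → 0 °C
Reagents that add atoms: N-phenylbis(trifluoromethanesulfonimide), O=S(=O)(N(c1ccccc1)S(=O)(=O)C(F)(F)F)C(F)(F)F
Why: Reductive triflation: conjugate hydride addition to the enone, whose carbonyl is too hindered for 1,2-attack, gives enolate 4 regiospecifically and O-sulfonylation fixes it as the tetrasubstituted enol triflate, the silyloxy stereocentre being untouched (its descriptor becomes S only because the ring double bond has moved).

Step 4
Reactants: 5 (4S)-4-[(tert-butyldimethylsilyl)oxy]-2,6,6-trimethylcyclohex-1-en-1-yl trifluoromethanesulfonate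
Product: 6 (4S)-4-hydroxy-2,6,6-trimethylcyclohex-1-en-1-yl trifluoromethanesulfonate
Conditions: HF·pyridine, THF, 0 °C → rt
Reagents that add atoms: none
Why: Fluoride-induced cleavage of the silyl ether under buffered, weakly acidic conditions leaves the enol triflate intact.

Step 5
Reactants: 6 (4S)-4-hydroxy-2,6,6-trimethylcyclohex-1-en-1-yl trifluoromethanesulfonate
Product: 7 (4R)-4-chloro-2,6,6-trimethylcyclohex-1-en-1-yl trifluoromethanesulfonate
Conditions: PPh3, N-chlorosuccinimide, CH2Cl2, 0 °C → rt
Reagents that add atoms: N-chlorosuccinimide, O=C1CCC(=O)N1Cl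
Why: Appel reaction: chloride displaces the alkoxyphosphonium group by SN2 with inversion, which turns the 4S alcohol into the 4R chloride (the equatorial 2α-chloride of the target), and doing it before the formyl group is present avoids vinylogous loss of HCl.

Step 6
Reactants: 7 (4R)-4-chloro-2,6,6-trimethylcyclohex-1-en-1-yl trifluoromethanesulfonate
Product: 8 (4R)-4-chloro-2,6,6-trimethylcyclohex-1-ene-1-carbaldehyde
Conditions: Pd(PPh3)4 (cat.), CO (1–3 atm), Bu3SnH (slow addition), LiCl, THF, 50 °C
Reagents that add atoms: carbon monoxide, [C-]#[O+]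
Why: Palladium-catalysed reductive carbonylation (formylation) of an enol triflate, by oxidative addition, CO insertion and hydride transfer from tin, gives the enal under neutral conditions that leave the secondary chloride alone.

Step 7
Reactants: 8 (4R)-4-chloro-2,6,6-trimethylcyclohex-1-ene-1-carbaldehyde; 9 4,4,5,5-tetramethyl-2-(propa-1,2-dien-1-yl)-1,3,2-dioxaborolane (allenylboronic acid pinacol ester)
Product: 10 (1R)-1-[(4R)-4-chloro-2,6,6-trimethylcyclohex-1-en-1-yl]but-3-yn-1-ol
Conditions: (R)-3,3′-bis(2,4,6-triisopropylphenyl)-BINOL hydrogen phosphate (cat.), 4 Å MS, toluene, 0 °C → rt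
Reagents that add atoms: none
Why: Chiral phosphoric acid-catalysed asymmetric propargylation: the allenylboronate adds through a closed six-membered SE2′ transition state held in the chiral pocket by hydrogen bonds to the boronate oxygen and the formyl hydrogen, so the catalyst sets C6 (R expected by analogy with aryl and alkenyl aldehydes) under weakly acidic conditions that spare the base-sensitive chloro enal.

Step 8
Reactants: 10 (1R)-1-[(4R)-4-chloro-2,6,6-trimethylcyclohex-1-en-1-yl]but-3-yn-1-ol; 11 oxirane
Product: 13 (1R,3E)-1-[(4R)-4-chloro-2,6,6-trimethylcyclohex-1-en-1-yl]-3-methylhex-3-ene-1,6-diol, via alkenylalane 12 (not isolated)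
Conditions: Me3Al, Cp2ZrCl2, CH2Cl2, 0 °C → rt; excess Me3Al removed in vacuo; n-BuLi, THF/hexane, −30 °C; oxirane, −30 → 0 °C; aq. Rochelle salt
Reagents that add atoms: trimethylaluminium, C[Al](C)C
Why: Zirconium-catalysed carboalumination adds methyl and aluminium syn across the terminal alkyne with methyl on the inner carbon, and the alkenylalanate made with n-BuLi opens oxirane with retention at the alkenyl carbon, so the trisubstituted alkene is E and carries C17, C11 and C12, while C6 rides through as its aluminium alkoxide.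

Step 9
Reactants: 13 (1R,3E)-1-[(4R)-4-chloro-2,6,6-trimethylcyclohex-1-en-1-yl]-3-methylhex-3-ene-1,6-diol
Product: 14 (1R,3E)-6-[(tert-butyldimethylsilyl)oxy]-1-[(4R)-4-chloro-2,6,6-trimethylcyclohex-1-en-1-yl]-3-methylhex-3-en-1-ol
Conditions: TBSCl (1 equiv), imidazole, CH2Cl2, 0 °C
Reagents that add atoms: tert-butyldimethylsilyl chloride, CC(C)(C)[Si](C)(C)Cl
Why: Selective silylation of the primary hydroxyl, the secondary allylic hydroxyl being flanked by the tetrasubstituted ring alkene and far slower.

Step 10
Reactants: 14 (1R,3E)-6-[(tert-butyldimethylsilyl)oxy]-1-[(4R)-4-chloro-2,6,6-trimethylcyclohex-1-en-1-yl]-3-methylhex-3-en-1-ol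
Product: 18 12-[(tert-butyldimethylsilyl)oxy]-2α-chloro-13,14,15,16-tetranorlabd-8(17)-en-6β-ol, via potassium alkoxide 15 (not isolated), via potassium enolate 16 (not isolated), via aldehyde 17 (not isolated)
Conditions: KN(SiMe3)2, 18-crown-6, THF, 0 °C → rt; AcOH (1 equiv), −78 °C; THF removed in vacuo; Me2AlCl (excess), CH2Cl2, −78 → 0 °C; aq. HCl work-up
Reagents that add atoms: none
Why: Alkoxide 15 undergoes the anionic oxy-Cope [3,3] shift through a chair transition state (C6–C7 broken, C9–C10 formed) to enolate 16, protonation gives aldehyde 17, and Me2AlCl then induces a type 2 intramolecular carbonyl-ene reaction in which C7 of the isopropenyl group bonds to C6 and a C17 hydrogen passes to oxygen. The closest known reactions are the anionic oxy-Cope rearrangement of acyclic 1,5-dien-3-ols, the tandem oxy-Cope/carbonyl-ene sequence, and the Lewis-acid type 2 ene cyclization of 5-methylhex-5-enals to 3-methylenecyclohexanols. Ring B is the only ring closed, by six-membered closure onto the terminal alkene carbon, the exocyclic methylene arising from the ene hydrogen shift. C9 and C10 are set by chirality transfer from C6 (6R, oxygen pseudoaxial so that the carbinol hydrogen sits between the C4 methyls) through the chair with the E alkene, which puts C11 equatorial and the C20 methyl β, reinforced by bond formation on the ring A face opposite the pseudoaxial C4 methyl of the chlorine-equatorial half-chair; C5 is set by protonation of the enolate on the α face, away from the two β-axial methyls; C6 is set by the concerted ene geometry, which needs the oxygen axial (β) on the forming chair to reach the C17 hydrogen. The step needs the [3,3] shift to beat fragmentation of the alkoxide and the ene to take hydrogen from C17 and not from C9, which the secondary alkoxide with a crown-separated potassium ion and the out-of-reach position of the C9 hydrogen across the forming ring should secure.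

Step 11
Reactants: 18 12-[(tert-butyldimethylsilyl)oxy]-2α-chloro-13,14,15,16-tetranorlabd-8(17)-en-6β-ol
Product: 19 2α-chloro-13,14,15,16-tetranorlabd-8(17)-ene-6β,12-diol
Conditions: Bu4NF, THF, 0 °C → rt
Reagents that add atoms: none
Why: Fluoride cleavage of the primary silyl ether has no effect on the hindered axial C6 alcohol, the alkene or the equatorial chloride.

Step 12
Reactants: 19 2α-chloro-13,14,15,16-tetranorlabd-8(17)-ene-6β,12-diol
Product: 20 2α-chloro-6β-hydroxy-13,14,15,16-tetranorlabd-8(17)-en-12-al
Conditions: TEMPO (cat.), PhI(OAc)2, CH2Cl2, rt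
Reagents that add atoms: none
Why: Oxoammonium (TEMPO) oxidation with PhI(OAc)2 as terminal oxidant converts the primary alcohol to the aldehyde and leaves the hindered axial secondary C6 alcohol untouched.

Step 13
Reactants: 20 2α-chloro-6β-hydroxy-13,14,15,16-tetranorlabd-8(17)-en-12-al; 21 maleimide (1H-pyrrole-2,5-dione)
Product: 22 3-[(2α-chloro-6β-hydroxy-13,14,15,16-tetranorlabd-8(17)-en-12-yl)carbonyl]pyrrolidine-2,5-dione (12-oxo precursor of the target, C13 epimers interconverting)
Conditions: 3-benzyl-5-(2-hydroxyethyl)-4-methylthiazolium chloride (cat.), Et3N, 1,4-dioxane, 70 °C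
Reagents that add atoms: none
Why: Stetter reaction: the thiazol-2-ylidene turns the aldehyde into an acyl anion equivalent (Breslow intermediate) that adds 1,4 to maleimide, which joins the intact imide ring through the C12–C13 bond and leaves C13 as a freely epimerizing centre between two carbonyl groups.

Step 14
Reactants: 22 3-[(2α-chloro-6β-hydroxy-13,14,15,16-tetranorlabd-8(17)-en-12-yl)carbonyl]pyrrolidine-2,5-dione
Product: 23 haterumaimide F (2α-chloro, 6β-hydroxy, 12S-hydroxy, 13R)
Conditions: RuCl(p-cymene)[(S,S)-TsDPEN] (cat.), HCO2H/Et3N 5:2, DMF, rt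
Reagents that add atoms: none
Why: Noyori asymmetric transfer hydrogenation with dynamic kinetic resolution: C13 epimerizes through the enol faster than the ketone is reduced, and the chiral ruthenium hydride reduces the 13R epimer from the face that gives the 12S alcohol, by analogy with the syn-selective reduction of α-substituted β-keto amides, while the C6 alcohol, alkene, chloride and imide are inert.

**Compound list**

1 | 2,6,6-trimethylcyclohex-2-ene-1,4-dione (ketoisophorone) | CC1=CC(=O)CC(C)(C)C1=O | starting material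
2 | (4R)-4-hydroxy-2,6,6-trimethylcyclohex-2-en-1-one | CC1(C)C[C@@H](O)C=C(C)C1=O | intermediate
3 | (4R)-4-[(tert-butyldimethylsilyl)oxy]-2,6,6-trimethylcyclohex-2-en-1-one | CC1(C)C[C@@H](O[Si](C)(C)C(C)(C)C)C=C(C)C1=O | intermediate
4 | lithium (4S)-4-[(tert-butyldimethylsilyl)oxy]-2,6,6-trimethylcyclohex-1-en-1-olate | [Li+].[O-]C1=C(C)C[C@H](O[Si](C)(C)C(C)(C)C)CC1(C)C | intermediate
5 | (4S)-4-[(tert-butyldimethylsilyl)oxy]-2,6,6-trimethylcyclohex-1-en-1-yl trifluoromethanesulfonate | CC1(C)C[C@@H](O[Si](C)(C)C(C)(C)C)CC(C)=C1OS(=O)(=O)C(F)(F)F | intermediate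
6 | (4S)-4-hydroxy-2,6,6-trimethylcyclohex-1-en-1-yl trifluoromethanesulfonate | CC1(C)C[C@@H](O)CC(C)=C1OS(=O)(=O)C(F)(F)F | intermediate
7 | (4R)-4-chloro-2,6,6-trimethylcyclohex-1-en-1-yl trifluoromethanesulfonate | CC1(C)C[C@H](Cl)CC(C)=C1OS(=O)(=O)C(F)(F)F | intermediate
8 | (4R)-4-chloro-2,6,6-trimethylcyclohex-1-ene-1-carbaldehyde | CC1(C)C[C@H](Cl)CC(C)=C1C=O | intermediate
9 | 4,4,5,5-tetramethyl-2-(propa-1,2-dien-1-yl)-1,3,2-dioxaborolane | C=C=CB1OC(C)(C)C(C)(C)O1 | starting material
10 | (1R)-1-[(4R)-4-chloro-2,6,6-trimethylcyclohex-1-en-1-yl]but-3-yn-1-ol | C#CC[C@@H](O)C1=C(C)C[C@@H](Cl)CC1(C)C | intermediate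
11 | oxirane | C1CO1 | starting material
12 | (E)-alkenyl(dimethyl)alane from 10, O-dimethylaluminium alkoxide (Al on C9, cis to the new methyl) | C[Al](C)/C=C(\C)C[C@@H](O[Al](C)C)C1=C(C)C[C@@H](Cl)CC1(C)C | intermediate
13 | (1R,3E)-1-[(4R)-4-chloro-2,6,6-trimethylcyclohex-1-en-1-yl]-3-methylhex-3-ene-1,6-diol | OCC/C=C(\C)C[C@@H](O)C1=C(C)C[C@@H](Cl)CC1(C)C | intermediate
14 | (1R,3E)-6-[(tert-butyldimethylsilyl)oxy]-1-[(4R)-4-chloro-2,6,6-trimethylcyclohex-1-en-1-yl]-3-methylhex-3-en-1-ol | CC(C)(C)[Si](C)(C)OCC/C=C(\C)C[C@@H](O)C1=C(C)C[C@@H](Cl)CC1(C)C | intermediate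
15 | potassium alkoxide of 14 | [K+].CC(C)(C)[Si](C)(C)OCC/C=C(\C)C[C@@H]([O-])C1=C(C)C[C@@H](Cl)CC1(C)C | intermediate
16 | potassium (Z)-enolate of 17 (C5=C6, oxygen cis to C10) | [K+].[O-]/C=C1/C(C)(C)C[C@H](Cl)C[C@]1(C)[C@@H](CCO[Si](C)(C)C(C)(C)C)C(C)=C | intermediate
17 | 12-[(tert-butyldimethylsilyl)oxy]-2α-chloro-13,14,15,16-tetranor-6,7-secolabd-7-en-6-al (formyl on C5 equatorial and cis to the C10 methyl; C9 as in the target) | O=C[C@H]1C(C)(C)C[C@H](Cl)C[C@]1(C)[C@@H](CCO[Si](C)(C)C(C)(C)C)C(C)=C | intermediate
18 | 12-[(tert-butyldimethylsilyl)oxy]-2α-chloro-13,14,15,16-tetranorlabd-8(17)-en-6β-ol | C=C1C[C@@H](O)[C@H]2C(C)(C)C[C@H](Cl)C[C@]2(C)[C@H]1CCO[Si](C)(C)C(C)(C)C | intermediate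
19 | 2α-chloro-13,14,15,16-tetranorlabd-8(17)-ene-6β,12-diol | C=C1C[C@@H](O)[C@H]2C(C)(C)C[C@H](Cl)C[C@]2(C)[C@H]1CCO | intermediate
20 | 2α-chloro-6β-hydroxy-13,14,15,16-tetranorlabd-8(17)-en-12-al | C=C1C[C@@H](O)[C@H]2C(C)(C)C[C@H](Cl)C[C@]2(C)[C@H]1CC=O | intermediate
21 | maleimide (1H-pyrrole-2,5-dione) | O=C1C=CC(=O)N1 | starting material
22 | 3-[(2α-chloro-6β-hydroxy-13,14,15,16-tetranorlabd-8(17)-en-12-yl)carbonyl]pyrrolidine-2,5-dione (C13 labile, drawn without descriptor) | C=C1C[C@@H](O)[C@H]2C(C)(C)C[C@H](Cl)C[C@]2(C)[C@H]1CC(=O)C1CC(=O)NC1=O | intermediate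
23 | haterumaimide F | C=C1C[C@@H](O)[C@H]2C(C)(C)C[C@H](Cl)C[C@]2(C)[C@H]1C[C@H](O)[C@H]1CC(=O)NC1=O | target

**Step count and risks**

Total step count: 14. Longest linear sequence: 14 steps (1 → 23); compounds 9, 11 and 21 are purchased.

Steps most likely to fail:

Step 10. The alkoxide may fragment (loss of the allyl unit) instead of rearranging. The Lewis-acid closure may also run stepwise through the C8 cation, so that the C6 hydroxyl ends equatorial or the double bond moves into the ring. The fallback sets C6 by hydride delivery instead of by the ene geometry; it sets out from 14 and comes back at 18. The rearrangement is run on its own (KN(SiMe3)2, 18-crown-6, THF, then aqueous NH4Cl) and aldehyde 17 is isolated. Ring B is then closed under conditions that are not asked to control C6 (Me2AlCl, or the bulkier methylaluminium bis(4-bromo-2,6-di-tert-butylphenoxide)), which should give 18 together with, or in place of, the 6α-alcohol F1. Dess–Martin periodinane with NaHCO3 converts both epimers to the β,γ-unsaturated 6-ketone F2. NaBH4 with CeCl3·7H2O in MeOH at −78 °C should then deliver hydride to the α face, the β face being blocked by the axial methyls on C4 and C10, and return 18.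

Step 13. The acidic N–H of maleimide may consume the base and starve the carbene, or maleimide may oligomerize faster than the acyl anion equivalent adds. The fallback protects the acceptor nitrogen; it sets out from 20 and comes back at 23. The Stetter reaction is run with commercial 1-(4-methoxybenzyl)-1H-pyrrole-2,5-dione to give the N-(4-methoxybenzyl) keto imide F3. The transfer hydrogenation of step 14 then gives the N-(4-methoxybenzyl) derivative of the target F4. (NH4)2Ce(NO3)6 in MeCN/H2O at 0 °C removes the benzyl group and gives 23.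

Step 14. The ruthenium catalyst may discriminate poorly between the two interconverting C13 epimers, or give the wrong facial sense at C12, on this ketone with two alkyl-type flanks. The fallback uses chelation control in place of catalyst control; it sets out from 22 and ends at 23. Zn(BH4)2 in Et2O/CH2Cl2 at −20 °C reduces the zinc chelate of the keto imide and should fix the 12,13-syn relationship. Without a bias between the two syn pairs this should give 23 together with the 12R,13S diastereomer F5, to be separated by chromatography.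

**Further compounds**

F1 | step 10 | 12-[(tert-butyldimethylsilyl)oxy]-2α-chloro-13,14,15,16-tetranorlabd-8(17)-en-6α-ol | C=C1C[C@H](O)[C@H]2C(C)(C)C[C@H](Cl)C[C@]2(C)[C@H]1CCO[Si](C)(C)C(C)(C)C
F2 | step 10 | 12-[(tert-butyldimethylsilyl)oxy]-2α-chloro-13,14,15,16-tetranorlabd-8(17)-en-6-one | C=C1CC(=O)[C@H]2C(C)(C)C[C@H](Cl)C[C@]2(C)[C@H]1CCO[Si](C)(C)C(C)(C)C
F3 | step 13 | 1-(4-methoxybenzyl)-3-[(2α-chloro-6β-hydroxy-13,14,15,16-tetranorlabd-8(17)-en-12-yl)carbonyl]pyrrolidine-2,5-dione | C=C1C[C@@H](O)[C@H]2C(C)(C)C[C@H](Cl)C[C@]2(C)[C@H]1CC(=O)C1CC(=O)N(Cc2ccc(OC)cc2)C1=O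
F4 | step 13 | N-(4-methoxybenzyl)haterumaimide F | C=C1C[C@@H](O)[C@H]2C(C)(C)C[C@H](Cl)C[C@]2(C)[C@H]1C[C@H](O)[C@H]1CC(=O)N(Cc2ccc(OC)cc2)C1=O
F5 | step 14 | (12R,13S)-diastereomer of haterumaimide F | C=C1C[C@@H](O)[C@H]2C(C)(C)C[C@H](Cl)C[C@]2(C)[C@H]1C[C@@H](O)[C@@H]1CC(=O)NC1=O
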